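The route rests on cutting the C6–C7 bond of the 14-membered carbocycle (cembrane numbering), where a methylene carbon meets the E-trisubstituted C7=C8 alkene, remote from the stereocentres C1, C2 and C13 and from the fused lactone ring. A cathodic nickel-catalysed decarboxylative alkenylation forms this bond and closes the macrocycle in one operation, with the alkene geometry carried in by an alkenyl iodide. Its precursor is a cis-β,γ-disubstituted γ-butyrolactone without the exocyclic methylene: the C2 arm (C3–C6) ends in an N-hydroxyphthalimide ester, and the C1 arm (C14–C7) carries the C13 silyl ether and the E-iodoalkene. Both arms derive from one alkenyl iodide made from pent-4-yn-1-ol.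

Key step: step 13

Numbering: C1 = ring-fusion CH bearing lactone carbon C15; C2 = ring-fusion CH–O; C3=C4, C7=C8 and C11=C12 = ring alkenes; C13 = oxygenated carbon; C14 = ring CH2; C16 = lactone carbonyl; C17 = exocyclic methylene carbon. The C2 descriptor changes from R to S when C17 is introduced; this is a priority change, not an inversion.

Assumption: (R)-TRIP [3,3'-bis(2,4,6-triisopropylphenyl)-1,1'-binaphthyl-2,2'-diyl hydrogen phosphate] is taken to steer pinacol allylboronates to the Re face of an aldehyde, as with simple aromatic and unsaturated aldehydes; if a trial showed the opposite sense, (S)-TRIP would be used in steps 4 and 9.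

Step 1
Reactants: 1 pent-4-yn-1-ol
Product: 3 (4E)-5-iodo-4-methylpent-4-en-1-ol, via alkenylalane 2 (not isolated)
Conditions: Me3Al (3 equiv), Cp2ZrCl2 (0.25 equiv), CH2Cl2, 0 °C to rt; then I2, THF, −30 to 0 °C; aq. K2CO3
Reagents that add atoms: trimethylaluminium C[Al](C)C; iodine II
Why: Negishi zirconium-catalysed carboalumination adds CH3 and Al syn across the terminal alkyne with aluminium on the terminal carbon, and iodinolysis of the C–Al bond with retention should give the E-iodide (the hydroxyl rides along as its aluminium alkoxide).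

Step 2
Reactants: 3 (4E)-5-iodo-4-methylpent-4-en-1-ol
Product: 4 (4E)-5-iodo-4-methylpent-4-enal
Conditions: TEMPO (10 mol%), PhI(OAc)2 (1.1 equiv), CH2Cl2, rt
Reagents that add atoms: none
Why: Oxoammonium (TEMPO/PhI(OAc)2) oxidation of a primary alcohol in anhydrous CH2Cl2 should stop at the aldehyde and leaves the alkenyl iodide untouched.

Step 3
Reactants: 4 (4E)-5-iodo-4-methylpent-4-enal; 5 2-(triphenylphosphoranylidene)propanal
Product: 6 (2E,6E)-7-iodo-2,6-dimethylhepta-2,6-dienal
Conditions: toluene, 90 °C
Reagents that add atoms: none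
Why: Wittig olefination with the stabilised formyl ylide should give the E-configured α-methyl enal, the aliphatic aldehyde 4 reacting much faster than the conjugated product.

Step 4
Reactants: 6 (2E,6E)-7-iodo-2,6-dimethylhepta-2,6-dienal; 7 2-allyl-4,4,5,5-tetramethyl-1,3,2-dioxaborolane
Product: 8 (4R,5E,9E)-10-iodo-5,9-dimethyldeca-1,5,9-trien-4-ol
Conditions: (R)-TRIP (5 mol%), 4 Å MS, toluene, −30 °C; aq. NaHCO3
Reagents that add atoms: none
Why: Chiral phosphoric acid-catalysed allylboration runs through a closed chair transition state in which the catalyst binds a boronate oxygen and the formyl hydrogen, so allyl transfer to the Re face of the enal should set C13 as R.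

Step 5
Reactants: 8 (4R,5E,9E)-10-iodo-5,9-dimethyldeca-1,5,9-trien-4-ol
Product: 9 tert-butyl{[(4R,5E,9E)-10-iodo-5,9-dimethyldeca-1,5,9-trien-4-yl]oxy}dimethylsilane
Conditions: TBSCl, imidazole, DMF, rt
Reagents that add atoms: tert-butyldimethylsilyl chloride CC(C)(C)[Si](C)(C)Cl
Why: Standard silylation of a secondary allylic alcohol gives a TBS ether that should survive hydroboration, oxidation, electrolysis and enolate chemistry and is removed by fluoride at the end.

Step 6
Reactants: 9 tert-butyl{[(4R,5E,9E)-10-iodo-5,9-dimethyldeca-1,5,9-trien-4-yl]oxy}dimethylsilane; 7 2-allyl-4,4,5,5-tetramethyl-1,3,2-dioxaborolane (4 equiv)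
Product: 10 2-[(2Z,5R,6E,10E)-5-(tert-butyldimethylsilyloxy)-11-iodo-6,10-dimethylundeca-2,6,10-trien-1-yl]-4,4,5,5-tetramethyl-1,3,2-dioxaborolane
Conditions: Ru(κ2-O2NO)(=CH-C6H4-2-OiPr)(κ2-C,C-L) (5 mol%; L = cyclometalated 1-(1-adamantyl)-3-(2,6-diisopropylphenyl)imidazolidin-2-ylidene), THF, 35 °C, argon purge
Reagents that add atoms: none
Why: Z-selective olefin cross-metathesis, in which the cyclometalated ruthenium catalyst holds both metallacyclobutane substituents on one side, should join the terminal alkene of 9 to allyl-B(pin) as the Z-allylboronate with loss of ethene, while the trisubstituted alkenes and the alkenyl iodide are too hindered to react.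

Step 7
Reactants: 3 (4E)-5-iodo-4-methylpent-4-en-1-ol
Product: 12 (2E)-6-hydroxy-3-methylhex-2-enal, via alkenyllithium alkoxide 11 (not isolated)
Conditions: t-BuLi (3.1 equiv), Et2O, −78 °C; DMF, −78 to 0 °C; aq. NH4Cl
Reagents that add atoms: N,N-dimethylformamide CN(C)C=O
Why: After deprotonation of the hydroxyl, iodine–lithium exchange proceeds with retention of the alkene geometry, and formylation of the alkenyllithium with DMF should give the E-enal on hydrolysis.

Step 8
Reactants: 12 (2E)-6-hydroxy-3-methylhex-2-enal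
Product: 13 (4E)-4-methyl-6-oxohex-4-en-1-yl acetate
Conditions: Ac2O, pyridine, CH2Cl2, 0 °C
Reagents that add atoms: acetic anhydride CC(=O)OC(C)=O
Why: Acetylation masks the primary hydroxyl so that it can neither add in oxa-Michael fashion to the enal nor disturb the acid catalyst of step 9, and the acetate is shed later in the alkaline peroxide work-up of step 10.

Step 9
Reactants: 10 2-[(2Z,5R,6E,10E)-5-(tert-butyldimethylsilyloxy)-11-iodo-6,10-dimethylundeca-2,6,10-trien-1-yl]-4,4,5,5-tetramethyl-1,3,2-dioxaborolane; 13 (4E)-4-methyl-6-oxohex-4-en-1-yl acetate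
Product: 14 (4E,6R,7S,9R,10E,14E)-9-(tert-butyldimethylsilyloxy)-7-ethenyl-6-hydroxy-15-iodo-4,10,14-trimethylpentadeca-4,10,14-trien-1-yl acetate
Conditions: (R)-TRIP (10 mol%), 4 Å MS, toluene, −30 to 0 °C; aq. NaHCO3
Reagents that add atoms: none
Why: In this chiral phosphoric acid-catalysed allylboration through a closed chair transition state, the Z geometry of 10 places the C14 substituent axial and so fixes the C1/C2 syn relationship (the later cis ring fusion), while the catalyst directs attack to the Re face of enal 13 and should set C2 as R and C1 as S independently of remote C13.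

Step 10
Reactants: 14 (4E,6R,7S,9R,10E,14E)-9-(tert-butyldimethylsilyloxy)-7-ethenyl-6-hydroxy-15-iodo-4,10,14-trimethylpentadeca-4,10,14-trien-1-yl acetate
Product: 16 (4E,6R,7R,9R,10E,14E)-9-(tert-butyldimethylsilyloxy)-7-(2-hydroxyethyl)-15-iodo-4,10,14-trimethylpentadeca-4,10,14-triene-1,6-diol, via alkylborane 15 (not isolated)
Conditions: 9-BBN (3 equiv), THF, 0 °C to rt; then 3 M NaOH, 30% H2O2, 0 °C to rt
Reagents that add atoms: hydrogen peroxide OO
Why: Hydroboration with bulky 9-BBN is selective for the monosubstituted vinyl group over the three trisubstituted alkenes and puts boron on the terminal carbon, and alkaline peroxide then oxidises the C–B bond and saponifies the primary acetate in the same flask without touching a stereocentre.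

Step 11
Reactants: 16 (4E,6R,7R,9R,10E,14E)-9-(tert-butyldimethylsilyloxy)-7-(2-hydroxyethyl)-15-iodo-4,10,14-trimethylpentadeca-4,10,14-triene-1,6-diol
Product: 17 (4E)-5-{(2R,3S)-3-[(2R,3E,7E)-2-(tert-butyldimethylsilyloxy)-8-iodo-3,7-dimethylocta-3,7-dien-1-yl]-5-oxooxolan-2-yl}-4-methylpent-4-enoic acid
Conditions: TEMPO (0.3 equiv), PhI(OAc)2 (5 equiv), MeCN–H2O (1:1), rt
Reagents that add atoms: water O
Why: TEMPO/PhI(OAc)2 oxidation is selective for primary alcohols, so the C16 aldehyde should be trapped by the C2 hydroxyl as a five-membered lactol and oxidised to the γ-lactone, while the isolated primary alcohol goes through its aldehyde hydrate to the carboxylic acid.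

Step 12
Reactants: 17 (4E)-5-{(2R,3S)-3-[(2R,3E,7E)-2-(tert-butyldimethylsilyloxy)-8-iodo-3,7-dimethylocta-3,7-dien-1-yl]-5-oxooxolan-2-yl}-4-methylpent-4-enoic acid; 18 N-hydroxyphthalimide
Product: 19 1,3-dioxoisoindolin-2-yl (4E)-5-{(2R,3S)-3-[(2R,3E,7E)-2-(tert-butyldimethylsilyloxy)-8-iodo-3,7-dimethylocta-3,7-dien-1-yl]-5-oxooxolan-2-yl}-4-methylpent-4-enoate
Conditions: N,N'-diisopropylcarbodiimide, DMAP (10 mol%), CH2Cl2, 0 °C to rt
Reagents that add atoms: none
Why: Carbodiimide (Steglich-type) esterification of the acid with N-hydroxyphthalimide gives the redox-active ester under neutral conditions that leave lactone, silyl ether and alkenyl iodide intact.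

Step 13
Reactants: 19 1,3-dioxoisoindolin-2-yl (4E)-5-{(2R,3S)-3-[(2R,3E,7E)-2-(tert-butyldimethylsilyloxy)-8-iodo-3,7-dimethylocta-3,7-dien-1-yl]-5-oxooxolan-2-yl}-4-methylpent-4-enoate
Product: 20 (1S,2R,3E,7E,11E,13R)-13-(tert-butyldimethylsilyloxy)-17-norcembra-3,7,11-trien-16,2-olide
Conditions: NiCl2(dme) (30 mol%), 2,2'-bipyridine (36 mol%), AgNO3 (30 mol%), LiCl (0.2 M), DMF, rt, undivided cell, Mg anode, reticulated vitreous carbon cathode, constant current; 19 added by syringe pump over 12 h (final 2 mM)
Reagents that add atoms: none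
Why: Proposed new method: at the cathode divalent nickel (bipyridine-ligated) is reduced to low-valent nickel, which inserts into the C7–I bond with retention of the E geometry, while electron transfer to the phthalimide ester cleaves N–O and releases CO2 and the primary C6 radical; the alkenylnickel captures that radical and reductive elimination from trivalent nickel forms C6–C7. The closest known reaction type is the intermolecular nickel-electrocatalytic decarboxylative alkenylation of redox-active esters with alkenyl iodides, run here as a macrocyclisation. The 14-membered ring closes at the metal (radical capture to a large nickelacycle, then C(sp3)–C(sp2) reductive elimination), so no endo or exo mode of radical attack on an alkene is involved. No stereocentre is formed, and C1, C2 and C13 lie far from the reacting atoms. The step needs retention of the 7E geometry and ring closure in preference to reduction of the radical, dimerisation or oligomerisation: stereoretentive oxidative addition and reductive elimination secure the first, and the cis-lactone, which holds both arms on one face, together with slow addition to about 2 mM secures the second. The substrate offers no competing trap, since the α-methylene group is absent, C13 carries a silyl ether and not an allylic acetate that low-valent nickel could ionise, and 3-exo attack of the C6 radical on C3=C4 is reversible and degenerate.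

Step 14
Reactants: 20 (1S,2R,3E,7E,11E,13R)-13-(tert-butyldimethylsilyloxy)-17-norcembra-3,7,11-trien-16,2-olide
Product: 24 (1S,2S,3E,7E,11E,13R)-13-(tert-butyldimethylsilyloxy)cembra-3,7,11,15(17)-tetraen-16,2-olide, via lithium enolate 21 (not isolated), via Mannich base 22 (not isolated), via ammonium iodide 23 (not isolated)
Conditions: LiN(iPr)2 (1.2 equiv), THF, −78 °C; CH2=NMe2+ I−, −78 °C to rt; then MeI, MeOH, rt; then aq. NaHCO3, CH2Cl2, rt
Reagents that add atoms: dimethylmethyleneammonium iodide C=[N+](C)C.[I-]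
Why: Kinetic enolate formation at C15 (the only enolisable position), Mannich alkylation with the iminium salt anti to the C1 substituent, exhaustive N-methylation and Hofmann-type β-elimination of trimethylamine should install the exocyclic C15=C17 methylene, the transient C15 stereocentre being destroyed.

Step 15
Reactants: 24 (1S,2S,3E,7E,11E,13R)-13-(tert-butyldimethylsilyloxy)cembra-3,7,11,15(17)-tetraen-16,2-olide
Product: 25 (1S,2S,3E,7E,11E,13R)-13-hydroxycembra-3,7,11,15(17)-tetraen-16,2-olide
Conditions: HF·pyridine, pyridine, THF, 0 °C to rt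
Reagents that add atoms: none
Why: Fluoride-mediated desilylation with buffered HF·pyridine should free the secondary allylic alcohol without conjugate addition to the α-methylene lactone or allylic ionisation.

Step 16
Reactants: 25 (1S,2S,3E,7E,11E,13R)-13-hydroxycembra-3,7,11,15(17)-tetraen-16,2-olide
Product: 26 (1S,2S,3E,7E,11E,13R)-13-acetoxycembra-3,7,11,15(17)-tetraen-16,2-olide
Conditions: Ac2O, pyridine, DMAP (cat.), CH2Cl2, 0 °C
Reagents that add atoms: acetic anhydride CC(=O)OC(C)=O
Why: DMAP-catalysed acylation of the secondary allylic alcohol with acetic anhydride should give the acetate with retention at C13.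

Compound list

1 | pent-4-yn-1-ol | C#CCCCO | starting material
2 | dimethyl[(1E)-5-(dimethylalumanyloxy)-2-methylpent-1-en-1-yl]alumane | C[Al](C)OCCC/C(C)=C/[Al](C)C | intermediate (not isolated)
3 | (4E)-5-iodo-4-methylpent-4-en-1-ol | OCCC/C(C)=C/I | intermediate
4 | (4E)-5-iodo-4-methylpent-4-enal | O=CCC/C(C)=C/I | intermediate
5 | 2-(triphenylphosphoranylidene)propanal | CC(C=O)=P(c1ccccc1)(c1ccccc1)c1ccccc1 | starting material
6 | (2E,6E)-7-iodo-2,6-dimethylhepta-2,6-dienal | O=C/C(C)=C/CC/C(C)=C/I | intermediate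
7 | 2-allyl-4,4,5,5-tetramethyl-1,3,2-dioxaborolane | C=CCB1OC(C)(C)C(C)(C)O1 | starting material
8 | (4R,5E,9E)-10-iodo-5,9-dimethyldeca-1,5,9-trien-4-ol | C=CC[C@@H](O)/C(C)=C/CC/C(C)=C/I | intermediate
9 | tert-butyl{[(4R,5E,9E)-10-iodo-5,9-dimethyldeca-1,5,9-trien-4-yl]oxy}dimethylsilane | C=CC[C@@H](O[Si](C)(C)C(C)(C)C)/C(C)=C/CC/C(C)=C/I | intermediate
10 | 2-[(2Z,5R,6E,10E)-5-(tert-butyldimethylsilyloxy)-11-iodo-6,10-dimethylundeca-2,6,10-trien-1-yl]-4,4,5,5-tetramethyl-1,3,2-dioxaborolane | CC1(C)OB(C/C=C\C[C@@H](O[Si](C)(C)C(C)(C)C)/C(C)=C/CC/C(C)=C/I)OC1(C)C | intermediate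
11 | lithium (4E)-5-lithio-4-methylpent-4-en-1-olate | [Li]OCCC/C(C)=C/[Li] | intermediate (not isolated)
12 | (2E)-6-hydroxy-3-methylhex-2-enal | O=C/C=C(\C)CCCO | intermediate
13 | (4E)-4-methyl-6-oxohex-4-en-1-yl acetate | CC(=O)OCCC/C(C)=C/C=O | intermediate
14 | (4E,6R,7S,9R,10E,14E)-9-(tert-butyldimethylsilyloxy)-7-ethenyl-6-hydroxy-15-iodo-4,10,14-trimethylpentadeca-4,10,14-trien-1-yl acetate | CC(=O)OCCC/C(C)=C/[C@H](O)[C@H](C=C)C[C@@H](O[Si](C)(C)C(C)(C)C)/C(C)=C/CC/C(C)=C/I | intermediate
15 | B-alkyl-9-borabicyclo[3.3.1]nonane adduct of 14 (boron on C16) | CC(=O)OCCC/C(C)=C/[C@H](O)[C@H](CCB1C2CCCC1CCC2)C[C@@H](O[Si](C)(C)C(C)(C)C)/C(C)=C/CC/C(C)=C/I | intermediate (not isolated)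
16 | (4E,6R,7R,9R,10E,14E)-9-(tert-butyldimethylsilyloxy)-7-(2-hydroxyethyl)-15-iodo-4,10,14-trimethylpentadeca-4,10,14-triene-1,6-diol | OCCC/C(C)=C/[C@H](O)[C@H](CCO)C[C@@H](O[Si](C)(C)C(C)(C)C)/C(C)=C/CC/C(C)=C/I | intermediate
17 | (4E)-5-{(2R,3S)-3-[(2R,3E,7E)-2-(tert-butyldimethylsilyloxy)-8-iodo-3,7-dimethylocta-3,7-dien-1-yl]-5-oxooxolan-2-yl}-4-methylpent-4-enoic acid | OC(=O)CC/C(C)=C/[C@@H]1OC(=O)C[C@@H]1C[C@@H](O[Si](C)(C)C(C)(C)C)/C(C)=C/CC/C(C)=C/I | intermediate
18 | N-hydroxyphthalimide | ON1C(=O)c2ccccc2C1=O | starting material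
19 | 1,3-dioxoisoindolin-2-yl (4E)-5-{(2R,3S)-3-[(2R,3E,7E)-2-(tert-butyldimethylsilyloxy)-8-iodo-3,7-dimethylocta-3,7-dien-1-yl]-5-oxooxolan-2-yl}-4-methylpent-4-enoate | O=C(CC/C(C)=C/[C@@H]1OC(=O)C[C@@H]1C[C@@H](O[Si](C)(C)C(C)(C)C)/C(C)=C/CC/C(C)=C/I)ON1C(=O)c2ccccc2C1=O | intermediate
20 | (1S,2R,3E,7E,11E,13R)-13-(tert-butyldimethylsilyloxy)-17-norcembra-3,7,11-trien-16,2-olide | C1C(=O)O[C@H]2/C=C(\C)CC/C=C(\C)CC/C=C(\C)[C@H](O[Si](C)(C)C(C)(C)C)C[C@@H]12 | intermediate
21 | lithium enolate of 20 (C15=C16–OLi) | C1=C(O[Li])O[C@H]2/C=C(\C)CC/C=C(\C)CC/C=C(\C)[C@H](O[Si](C)(C)C(C)(C)C)C[C@@H]12 | intermediate (not isolated)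
22 | (1S,2R,3E,7E,11E,13R,15R)-13-(tert-butyldimethylsilyloxy)-17-(dimethylamino)cembra-3,7,11-trien-16,2-olide | CN(C)C[C@@H]1C(=O)O[C@H]2/C=C(\C)CC/C=C(\C)CC/C=C(\C)[C@H](O[Si](C)(C)C(C)(C)C)C[C@@H]12 | intermediate (not isolated)
23 | N-methyl quaternary ammonium iodide of 22 | C[N+](C)(C)C[C@@H]1C(=O)O[C@H]2/C=C(\C)CC/C=C(\C)CC/C=C(\C)[C@H](O[Si](C)(C)C(C)(C)C)C[C@@H]12.[I-] | intermediate (not isolated)
24 | (1S,2S,3E,7E,11E,13R)-13-(tert-butyldimethylsilyloxy)cembra-3,7,11,15(17)-tetraen-16,2-olide | C=C1C(=O)O[C@H]2/C=C(\C)CC/C=C(\C)CC/C=C(\C)[C@H](O[Si](C)(C)C(C)(C)C)C[C@@H]12 | intermediate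
25 | (1S,2S,3E,7E,11E,13R)-13-hydroxycembra-3,7,11,15(17)-tetraen-16,2-olide | C=C1C(=O)O[C@H]2/C=C(\C)CC/C=C(\C)CC/C=C(\C)[C@H](O)C[C@@H]12 | intermediate
26 | (1S,2S,3E,7E,11E,13R)-13-acetoxycembra-3,7,11,15(17)-tetraen-16,2-olide (CNP0182196.1) | C=C1C(=O)O[C@H]2/C=C(\C)CC/C=C(\C)CC/C=C(\C)[C@H](OC(C)=O)C[C@@H]12 | target

Total step count: 16. Longest linear sequence: 14 steps (steps 1–6, then 9–16); the second arm needs only steps 7 and 8 from the shared iodide 3.

Steps most likely to fail

Step 13. The C6 radical may be reduced to the alkane, or may couple between molecules (dimers, oligomers), faster than the tethered alkenylnickel captures it. Low-valent nickel may also ionise the allylic C2–O bond of the lactone. The fallback uses known chemistry and sets out from 19. Photochemical decarboxylative borylation (bis(catecholato)diboron, N,N-dimethylacetamide, blue light, then pinacol and Et3N) would turn the redox-active ester into the primary C6 pinacol boronate F1. An intramolecular Suzuki–Miyaura coupling of this alkylboronate with the C7 iodide under high dilution (Pd(OAc)2, RuPhos, K3PO4, toluene–water, 80 °C, slow addition, acidic work-up to re-close any opened lactone) would then form the same C6–C7 bond with retention of the alkene geometry and return to the route at 20.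

Step 9. Facial selectivity may be poor: the hindered Z-boronate may react partly by the uncatalysed background pathway, or the catalyst may suit the β,β-disubstituted enal badly, so that both syn diastereomers form. The fallback sets out from 10. Transesterification with diethanolamine would give the diethanolamine boronate F2, and exchange of F2 with diisopropyl (2S,3S)-tartrate (ether/brine) would give the tartrate-modified Z-allylboronate F3. Its stoichiometric, reagent-controlled addition to 13 (toluene, 4 Å MS, −78 °C) passes through the same closed chair transition state; the (S,S)-tartrate is expected to favour Re-face attack. This should again give the syn adduct and return to the route at 14. Because C13 is already set, the minor syn isomer is a diastereomer and can be removed by chromatography.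

Step 6. The Z geometry may erode through secondary metathesis or isomerisation, or conversion may stall because allyl-B(pin) homodimerises. Any E-boronate would end as the trans-lactone. The fallback sets out from 6. Phosphoric acid-catalysed propargylation with allenylboronic acid pinacol ester ((R)-TRIP, 4 Å MS, toluene, 0 °C) would give the (R)-homopropargylic alcohol F4, and silylation (TBSCl, imidazole) its TBS ether F5. Deprotonation of the terminal alkyne with LiN(iPr)2 at −78 °C (no halogen–metal exchange at the alkenyl iodide) and Matteson-type homologation with ICH2B(pin) would give the propargylic pinacol boronate F6. Lindlar semi-hydrogenation (Pd/CaCO3 poisoned with Pb(OAc)2, quinoline, H2, stopped after one equivalent) would then deliver the Z-allylboronate and return to the route at 10.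

Further compounds

F1 | step 13 | 2-{(3E)-4-[(2R,3S)-3-[(2R,3E,7E)-2-(tert-butyldimethylsilyloxy)-8-iodo-3,7-dimethylocta-3,7-dien-1-yl]-5-oxooxolan-2-yl]-3-methylbut-3-en-1-yl}-4,4,5,5-tetramethyl-1,3,2-dioxaborolane | CC1(C)OB(CC/C(C)=C/[C@@H]2OC(=O)C[C@@H]2C[C@@H](O[Si](C)(C)C(C)(C)C)/C(C)=C/CC/C(C)=C/I)OC1(C)C
F2 | step 9 | 2-[(2Z,5R,6E,10E)-5-(tert-butyldimethylsilyloxy)-11-iodo-6,10-dimethylundeca-2,6,10-trien-1-yl]-1,3,6,2-dioxazaborocane | C(/C=C\C[C@@H](O[Si](C)(C)C(C)(C)C)/C(C)=C/CC/C(C)=C/I)B1OCCNCCO1
F3 | step 9 | diisopropyl (4S,5S)-2-[(2Z,5R,6E,10E)-5-(tert-butyldimethylsilyloxy)-11-iodo-6,10-dimethylundeca-2,6,10-trien-1-yl]-1,3,2-dioxaborolane-4,5-dicarboxylate | CC(C)OC(=O)[C@H]1OB(C/C=C\C[C@@H](O[Si](C)(C)C(C)(C)C)/C(C)=C/CC/C(C)=C/I)O[C@@H]1C(=O)OC(C)C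
F4 | step 6 | (4R,5E,9E)-10-iodo-5,9-dimethyldeca-5,9-dien-1-yn-4-ol | C#CC[C@@H](O)/C(C)=C/CC/C(C)=C/I
F5 | step 6 | tert-butyl{[(4R,5E,9E)-10-iodo-5,9-dimethyldeca-5,9-dien-1-yn-4-yl]oxy}dimethylsilane | C#CC[C@@H](O[Si](C)(C)C(C)(C)C)/C(C)=C/CC/C(C)=C/I
F6 | step 6 | 2-[(5R,6E,10E)-5-(tert-butyldimethylsilyloxy)-11-iodo-6,10-dimethylundeca-6,10-dien-2-yn-1-yl]-4,4,5,5-tetramethyl-1,3,2-dioxaborolane | CC1(C)OB(CC#CC[C@@H](O[Si](C)(C)C(C)(C)C)/C(C)=C/CC/C(C)=C/I)OC1(C)C
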